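The constants come from no measurement; no experiment stands behind them.

I counted partner.

    substrate → intermediate (k1 = 0.0232 min⁻¹)
    partner + intermediate → target (k2 = 304 M⁻¹ min⁻¹)
    partner + target → over-reaction product (k3 = 1.36 M⁻¹ min⁻¹)
    partner → decomposed reagent (k4 = 0.112 min⁻¹)

common to all: time 80 min

| flask | substrate | partner | remark |
|---|---|---|---|
| eta | 0.020 M (in portions, 3, over 30 min) | 0.0140 M | first portion at the start, last at 30 min |
| epsilon | 0.020 M | 0.0140 M | everything together at the start |
| delta | 0.020 M | 0.0140 M (fed, over 30 min) | all else is in the flask from the start; the feed brings no volume worth counting |
| alpha | 0.020 M (fed, over 30 min) | 0.0140 M | all else is in the flask from the start; the feed brings no volume worth counting |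

- which flask leads in amount of target, in percent of the substrate charged ("all alike" within 1.5 percentage points) (eta / epsilon / delta / alpha / all alike)
- how much target is there at the end, in percent of the substrate charged: eta
- how much target is there at the end, in percent of the substrate charged: epsilon
- how much target is there at the end, in percent of the substrate charged: delta
- how much target is there at the end, in percent of the substrate charged: alpha

Partner, the limiting reagent, was charged at less than the substrate, 0.0140 M against 0.020 M, and it also decomposes, so I kept a ledger of its moles. With partner as charged, capture of intermediate runs at 4.26 min⁻¹, far faster than the 0.0232 min⁻¹ of its release. I therefore froze intermediate at a low level and took release as the rate-limiting step, so that each intermediate released cost one partner while partner lasted. What I carried was the release rate, the rate at which the whole substrate charge hands out intermediate at the start, 4.64 × 10⁻⁴ M min⁻¹.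

In epsilon, partner at first decomposes at 0.00157 M min⁻¹, faster than the release. With the release rate held, I reckoned partner to reach zero at 13.2 min, and the first-order loss of substrate gave 26.4% of it reacted by that time. In delta, the feed of 4.67 × 10⁻⁴ M min⁻¹ runs level with the release at the start, and the same first-order loss gave 50.1% of the substrate reacted during the feed. I closed the books there as an estimate, leaving out over-reaction and entering the rest of each partner charge as decomposed:

| Entry | epsilon | delta |
|---|---|---|
| Partner to target | 0.00527 M | 0.0100 M |
| Partner decomposed | 0.00873 M | 0.00400 M |

Eta began with a release of 1.55 × 10⁻⁴ M min⁻¹, less than the release rate of the whole charge, and alpha began with its substrate still to be fed, so I put both below epsilon without a figure.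

The forecast named delta and gave 15.5% for eta, 27.5% for epsilon, 50% for delta and 13% for alpha, on the grounds that “Feeding the partner keeps it alive and matched to the intermediate's release”.

The flasks gave 13.5% for eta, 25.2% for epsilon, 49.8% for delta and 11.5% for alpha, so delta led, as forecast. At the end of its feed, delta held 9.11% of its partner charge, and its decomposed reagent ended at 0.00358 M, against 0.00863 M in epsilon. In the neighbour delta with 0.050 M of substrate, the release rate scales to 0.00116 M min⁻¹, more than the feed, and the partner charge is 28.0% of that substrate. That flask gave 26.3% of target, with decomposed reagent at 7.83 × 10⁻⁴ M.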